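## Structural features

The target is a spiro[5.5]undecane of the chamigrane type: ring A (C1–C6) and ring B (C6–C11) share only the quaternary carbon C6. Ring A carries an exocyclic methylene at C1, a secondary alcohol at C3, a secondary bromide at C4 cis to that alcohol, and a gem-dimethyl group at C5. Ring B carries a tertiary methyl carbinol at C9 and a secondary chloride at C10, again cis to each other. The five stereocentres (3R,4S,6S,9R,10S) form two adjacent pairs, C3/C4 and C9/C10, which communicate only through C6; C6 lies between the fully substituted C5 and the sp2 carbon C1 and is the most congested atom. The exocyclic alkene is fragile (acid moves it into the ring, and with a ketone at C3 it slips into conjugation), the two halohydrins are base-sensitive, and the C9 carbinol ionises easily, above all while it is still allylic. The real difficulties are three: building C6 with the right sense relative to C9; placing chlorine on C10, where the neighbouring quaternary C9 rules out an SN2 entry; and relaying configuration from ring B to C3/C4 across a spiro atom whose two ring B arms (C7 and C11) differ only at the remote C10. The key step exploits the fact that C7–C8–C9(Me)(O)–C10=C11 is the vinyl carbinol half of (R)-linalool with C9 already R: when the terminal carbon C11 attacks a cation at C6, positive charge appears on C10, exactly where chloride is wanted, so one operation closes ring B and forms C6–C11 and C10–Cl.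

## Logic of the disconnections

19 is traced back to 18 by cutting the O–Si bond at C9. The tertiary C9 oxygen must stay masked from the first step to the last, because it is allylic and ionisable until ring B is closed. The forward step has to free a hindered tertiary silyl ether without touching the halides or the exocyclic alkene.

18 is traced back to 15 by returning the hydrogen on C2 and moving the alkene from C1=CH2 to C1=C2, with the methylene carbon becoming CH2OH. A C3 ketone and a C1 methylene cannot be handled together, and base-mediated deconjugation of an α′-bromo enone is not viable: the C4 proton is the most acidic one, and an extended enolate would carry a leaving group at C4. The alkene is therefore moved only after C3 has become a carbinol, by a reductive allylic transposition. The forward step must activate the primary allylic alcohol in the presence of the hindered secondary one.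

15 is traced back to 14 by cutting the C–O bond of the hydroxymethyl group. The C1 methyl is the only allylic C–H site on the more substituted alkene carbon, so an ene-type oxidation is directed there. The forward step must leave the C3 carbinol untouched.

14 is traced back to 13 by cutting the C3–H bond. The carbonyl at C3 is what allows bromine to be put on C4, and its reduction sets the cis bromohydrin. The forward step needs 1,2-selectivity and hydride delivery from the face opposite the axial C5 methyl.

13 is traced back to 11 (through 12) by cutting C4–Br. In the conjugated enone only C4 can be enolised kinetically (C2 is vinylic, the methyl is γ), so the regiochemistry is enforced by the substrate. The price is that C4 must be set relative to ring B, whose two arms at C6 are nearly alike; the forward step relies on the equatorial preference of bromine, separation of the C4 epimers and recycling.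

11 is traced back to 10 by cutting the C3=O bond. C3 is the only ring allylic methylene of 10 (C6 is quaternary), so an allylic oxidation has one ring site to choose. The forward step must prefer this methylene to the vinylic methyl.

10 is traced back to 9 by cutting C6–C11 and C10–Cl, which opens ring B. This removes a ring, the spiro quaternary centre and two stereocentres at once, and leaves a tertiary allylic alcohol whose C9 centre comes from the chiral pool. The forward step must do four things: ionise C6 and not the C9 allylic ether; let C11 attack C6 and not C2; pass through one chair; and capture chloride at C10 before a 1,2-shift or an oxygen attack intervenes. A tert-butyldimethylsilyl ether is chosen over a smaller trialkylsilyl group: it resists the acid formed in the ionisation, its bulk disfavours attack of the C9 oxygen on C6 (five atoms away), and it slows silyl migration in 8.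

9 is traced back to 6 and 7 (through 8) by cutting C6–C7. This is a convergent carbonyl addition; the configuration created at C6 is irrelevant because it is erased on ionisation. The forward step needs a primary alkyllithium with a γ-silyloxy group to add to a hindered ketone without silyl migration.

6 is traced back through 5, 4, 3 and 2 to 1. Ozonolysis of the trisubstituted alkene of 2 leaves three carbons on C9 (two methylenes and the aldehyde carbon), but ring B needs only C7 and C8. Reduction and iodination of 3 would therefore put three methylenes between C6 and C9 and lead to a seven-membered ring. The aldehyde carbon is instead oxidised and excised by decarboxylative iodination. The forward steps must cleave only the electron-rich alkene and must tolerate the vinyl group and the silyl ether under radical conditions.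

## Other disconnections considered

Alternative 1: The cut is C3–C4 and C4–C5 of ring A: C4 is inserted as a one-carbon unit into the spiro cyclopentanone A2. In the forward step LiCHBr2 adds to the C3 carbonyl of A2, BuLi generates the β-oxido carbenoid, C5 migrates to C4 with loss of bromide, and the C3–C4 enolate so formed is brominated to give the α-bromo ketone A1.
- In favour: the enolate is regiodefined, so bromine enters at C4 with the exocyclic methylene already in place. On this point the alternative is better than the chosen plan, which spends steps 10 and 11 on moving the alkene. The C7=C8 alkene next to C6 also makes the two arms of ring B clearly different, a better relay to C4 than the saturated ring B of 13. The ring expansion is a precedented reaction class, which the chosen key step is not.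
- Against: C2 (an allylic methylene) can migrate in competition with C5. The carbenoid reagent must add to a neopentyl carbonyl whose other α-position is doubly activated for enolisation. A β,γ-unsaturated ketone is exposed to alkyllithium base. A2 needs its own enantioselective synthesis with quaternary carbons at C5 and C6. After A1, ring B still requires ketal removal, chlorination at C10, methyl addition to C9 and saturation of C7=C8, with C9 and C10 set by substrate control.
- Comparison: the chosen plan takes C9 from the chiral pool and C10 from the ring closure itself, which is the stronger position for ring B. In step count the alternative is expected to be the longer of the two.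

Alternative 2: The cut is C2–C3 of ring A, leading to the acyclic α-bromo aldehyde A4 that carries an isopropenyl group on C6. In the forward step Me2AlCl activates the aldehyde, the isopropenyl CH2 bonds to C3 and a methyl hydrogen moves to oxygen, giving the cis-bromohydrin ketal A3.
- In favour: ring A, the homoallylic alcohol and the exocyclic methylene arise together, and C3 is never a ketone. On the ring A end game this is better than the chosen plan, and the carbonyl-ene closure is an established reaction class.
- Against: the α-bromo aldehyde is configurationally labile and lies next to the quaternary C5, so its enantioselective preparation is hard. The cis relationship depends on one particular chair. Ring B is a symmetric ketal, so C6 is not yet a stereocentre. C9 and C10 (and with them C6) would later have to be created on an achiral ring under remote control from C3/C4, which is the mirror image of the relay problem of the chosen plan but with three centres instead of one. Chlorination of the C9 ketone cannot tell C8 from C10.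
- Comparison: on ring B the chosen plan is clearly better. In step count the alternative loses because A4 needs two adjacent quaternary carbons built in an open chain.

Alternative 3: The cut is C1–C6, leading to the vinyl bromide A6. In the forward step Pd(OAc)2, BINAP and Ag3PO4 give oxidative addition to zerovalent palladium, 6-exo insertion into C6=C7 and β-hydride elimination toward C8, to give the spiro diene A5.
- In favour: the spiro centre is set by the catalyst and not by substrate bias, the methylene arrives in place, and asymmetric Heck spirocyclisation has precedent. On precedent and on absolute control of C6 the alternative is better than the chosen plan.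
- Against: the insertion has to build a quaternary carbon next to the gem-dimethyl carbon on a trisubstituted alkene. The existing C3 stereocentre creates matched and mismatched cases. A5 still has a methylene at C4, so bromine would need a C3 ketone that, with the methylene at C1, enolises toward C2. Here the chosen plan is better, because its conjugated enone enforces enolisation toward C4. Ring B needs the same later elaboration as in alternative 1.
- Comparison: the chosen plan is shorter and makes C9 and C10 more directly; the alternative is the safer of the two in its ring-forming step.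

Key step: step 6

Assumption 1: 1 and 7 are bought; the enantiomeric purity of 19 is that of commercial (R)-(−)-linalool, which is taken as enantiopure.
Assumption 2: all spiro compounds are named with the atom numbers C1–C11 defined under Structural features, not with lowest-locant numbering.

## Route

Step 1
Reactants: 1 (R)-linalool
Product: 2 tert-butyl{[(3R)-3,7-dimethylocta-1,6-dien-3-yl]oxy}dimethylsilane
Conditions: TBSOTf, 2,6-lutidine, CH2Cl2, 0 °C to rt
Reagents that add atoms: tert-butyldimethylsilyl triflate, CC(C)(C)[Si](C)(C)OS(=O)(=O)C(F)(F)F
Why: Silylation of a tertiary alcohol needs the silyl triflate; the C9 centre is not touched, and the bulky ether is chosen for the reasons given under the key disconnection.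

Step 2
Reactants: 2 tert-butyl{[(3R)-3,7-dimethylocta-1,6-dien-3-yl]oxy}dimethylsilane
Product: 3 (4R)-4-[(tert-butyldimethylsilyl)oxy]-4-methylhex-5-enal
Conditions: O3 (1 equiv, dye end point), CH2Cl2/MeOH, −78 °C; then Me2S, −78 °C to rt
Reagents that add atoms: ozone, [O-][O+]=O
Why: Ozonolysis with reductive work-up; the electron-rich trisubstituted alkene reacts far faster than the monosubstituted vinyl group, which is further deactivated by the allylic silyloxy group.

Step 3
Reactants: 3 (4R)-4-[(tert-butyldimethylsilyl)oxy]-4-methylhex-5-enal
Product: 4 (4R)-4-[(tert-butyldimethylsilyl)oxy]-4-methylhex-5-enoic acid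
Conditions: NaClO2, NaH2PO4, 2-methylbut-2-ene, t-BuOH/H2O, 0 °C to rt
Reagents that add atoms: sodium chlorite, [Na+].[O-]Cl=O
Why: Pinnick oxidation; the buffered medium spares the tertiary silyl ether and the scavenger protects the vinyl group from hypochlorite.

Step 4
Reactants: 4 (4R)-4-[(tert-butyldimethylsilyl)oxy]-4-methylhex-5-enoic acid
Product: 6 tert-butyl{[(3R)-5-iodo-3-methylpent-1-en-3-yl]oxy}dimethylsilane, via Barton ester 5 (not isolated)
Conditions: 1-hydroxypyridine-2(1H)-thione, DCC, DMAP (cat.), CH2Cl2, 0 °C to rt, dark; then CHI3, hν (tungsten lamp), rt
Reagents that add atoms: iodoform, IC(I)I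
Why: Barton decarboxylative iodination removes the surplus carbon and leaves exactly C7 and C8 on C9; the primary radical takes iodine from iodoform faster than it can add to the distant vinyl group (only 4-exo or 5-endo modes are open).

Step 5
Reactants: 6 tert-butyl{[(3R)-5-iodo-3-methylpent-1-en-3-yl]oxy}dimethylsilane; 7 2,6,6-trimethylcyclohex-2-en-1-one
Product: 9 1-{(3R)-3-[(tert-butyldimethylsilyl)oxy]-3-methylpent-4-en-1-yl}-2,6,6-trimethylcyclohex-2-en-1-ol as a mixture of carbinol epimers, via alkyllithium 8 (not isolated)
Conditions: 6, t-BuLi (2.1 equiv), Et2O/pentane, −78 °C; then 7, −78 to 0 °C; then H2O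
Reagents that add atoms: none
Why: Lithium–iodine exchange followed by 1,2-addition of the primary alkyllithium to the enone carbonyl, which has no α-hydrogen; the new centre at C6 is formed without control, which does not matter because it is erased in step 6; ether/pentane at low temperature and the bulky silyl group hold back O-to-C silyl migration in 8.

Step 6
Reactants: 9 1-{(3R)-3-[(tert-butyldimethylsilyl)oxy]-3-methylpent-4-en-1-yl}-2,6,6-trimethylcyclohex-2-en-1-ol
Product: 10 tert-butyl{[(6R,9R,10S)-10-chloro-1,5,5,9-tetramethylspiro[5.5]undec-1-en-9-yl]oxy}dimethylsilane
Conditions: SnCl4 (1.5 equiv), CH2Cl2, −78 °C; then aq. NaHCO3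
Reagents that add atoms: tin tetrachloride, Cl[Sn](Cl)(Cl)Cl
Why: Proposed new method: SnCl4 binds the free tertiary hydroxyl at C6 and ionises it to a trisubstituted allyl cation spread over C6 and C2 (both epimers of 9 give the same ion), the terminal vinyl carbon C11 bonds to C6, and chloride from the tin counter-ion adds to C10 on the opposite face of the alkene; the closest known reaction types are SnCl4-mediated halide-terminated Prins and cation–olefin cyclisations of terminal vinyl groups and polyene cyclisations started from tertiary allylic alcohols, whereas alkenes with an allylic silyloxy group are known mainly from the Prins–pinacol manifold, where a 1,2-shift ends the reaction. Ring B closes in the 6-endo-trig mode through a chair; bonding of C11 to C2 would need an eight-membered ring, and 5-exo attack by C10 would leave a primary cation. C6 is set by the chair that keeps the fully substituted C5 equatorial and the flat C1 axial on the forming ring. C10 is set by anti addition across C10=C11, which puts chlorine equatorial; its sense relative to C9 follows from the chair with the C9 methyl equatorial and the silyloxy group axial (the inside position, with the C8–C9 bond aligned with the developing p orbital at C10), so chlorine ends cis to the C9 oxygen. The step needs ionisation at C6 and not at the C9 allylic ether (free hydroxyl against a hindered silyl ether, and the better-stabilised cation), carbon and not oxygen attack on C6 (the bulky silyl group and the reversibility of oxonium formation speak against an oxaspiro[4.5]decene), and chloride capture faster than migration of C8 or of hydride to C10, which is the least secure point.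

Step 7
Reactants: 10 tert-butyl{[(6R,9R,10S)-10-chloro-1,5,5,9-tetramethylspiro[5.5]undec-1-en-9-yl]oxy}dimethylsilane
Product: 11 (6R,9R,10S)-9-[(tert-butyldimethylsilyl)oxy]-10-chloro-1,5,5,9-tetramethylspiro[5.5]undec-1-en-3-one
Conditions: Rh2(cap)4 (1 mol %), t-BuOOH (aq.), CH2Cl2, rt
Reagents that add atoms: tert-butyl hydroperoxide, CC(C)(C)OO
Why: Catalytic allylic oxidation by tert-butylperoxyl radicals; C3 is the only ring allylic methylene (C6 is quaternary) and such methylenes are oxidised in preference to a vinylic methyl, giving the conjugated enone.

Step 8
Reactants: 11 (6R,9R,10S)-9-[(tert-butyldimethylsilyl)oxy]-10-chloro-1,5,5,9-tetramethylspiro[5.5]undec-1-en-3-one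
Product: 13 (4S,6S,9R,10S)-4-bromo-9-[(tert-butyldimethylsilyl)oxy]-10-chloro-1,5,5,9-tetramethylspiro[5.5]undec-1-en-3-one, via silyl dienol ether 12 (not isolated)
Conditions: LiN(i-Pr)2, THF, −78 °C; Me3SiCl; then NBS, THF, −78 to 0 °C; C4 epimers separated, 4R epimer re-equilibrated (DBU cat.) and recycled
Reagents that add atoms: N-bromosuccinimide, O=C1CCC(=O)N1Br
Why: Kinetic deprotonation of the enone can only occur at C4 (as in other β-methyl cyclohexenones with a neopentyl α′-methylene), and bromination of the cross-conjugated silyl dienol ether puts bromine on that carbon; the bromo ketone is epimerisable and settles with bromine equatorial, but the two ring A half-chairs differ only in whether C7 or C11 is axial, so little intrinsic preference for 4S is expected, and the step is planned with separation of the diastereomers and recycling of the 4R epimer.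

Step 9
Reactants: 13 (4S,6S,9R,10S)-4-bromo-9-[(tert-butyldimethylsilyl)oxy]-10-chloro-1,5,5,9-tetramethylspiro[5.5]undec-1-en-3-one
Product: 14 (3R,4S,6S,9R,10S)-4-bromo-9-[(tert-butyldimethylsilyl)oxy]-10-chloro-1,5,5,9-tetramethylspiro[5.5]undec-1-en-3-ol
Conditions: i-Bu2AlH, CH2Cl2, −78 °C; then aq. Rochelle salt
Reagents that add atoms: none
Why: 1,2-Reduction of the enone; with bromine equatorial at C4 the axial methyl on C5 shields one face of the carbonyl, hydride enters from the other, and the hydroxyl ends pseudo-axial and cis to bromine, where no epoxide can form.

Step 10
Reactants: 14 (3R,4S,6S,9R,10S)-4-bromo-9-[(tert-butyldimethylsilyl)oxy]-10-chloro-1,5,5,9-tetramethylspiro[5.5]undec-1-en-3-ol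
Product: 15 (3R,4S,6S,9R,10S)-4-bromo-9-[(tert-butyldimethylsilyl)oxy]-10-chloro-1-(hydroxymethyl)-5,5,9-trimethylspiro[5.5]undec-1-en-3-ol
Conditions: SeO2 (cat.), t-BuOOH, CH2Cl2, rt
Reagents that add atoms: selenium dioxide, O=[Se]=O; tert-butyl hydroperoxide, CC(C)(C)OO
Why: Selenium dioxide allylic hydroxylation (ene reaction, then 2,3-shift) takes a hydrogen from a substituent on the more substituted alkene carbon, and on C1 only the methyl offers one, the same regiochemistry as for prenyl-type allylic alcohols and esters; no stereocentre is formed.

Step 11
Reactants: 15 (3R,4S,6S,9R,10S)-4-bromo-9-[(tert-butyldimethylsilyl)oxy]-10-chloro-1-(hydroxymethyl)-5,5,9-trimethylspiro[5.5]undec-1-en-3-ol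
Product: 18 (3R,4S,6S,9R,10S)-4-bromo-9-[(tert-butyldimethylsilyl)oxy]-10-chloro-5,5,9-trimethyl-1-methylidenespiro[5.5]undecan-3-ol, via sulfonylhydrazine adduct 16 (not isolated), via allylic diazene 17 (not isolated)
Conditions: 2-O2NC6H4SO2NHNH2, PPh3, DEAD, N-methylmorpholine, −30 °C; then rt
Reagents that add atoms: none
Why: Mitsunobu displacement of the primary allylic alcohol by 2-nitrobenzenesulfonylhydrazide, loss of sulfinic acid on warming and retro-ene loss of N2 from the diazene put hydrogen on C2 and the alkene on C1=CH2 (reductive allylic transposition); the hindered secondary C3 hydroxyl next to the brominated carbon should react much more slowly, and the trans placement of CH2OH and C3 on the ring alkene excludes dihydrofuran formation.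

Step 12
Reactants: 18 (3R,4S,6S,9R,10S)-4-bromo-9-[(tert-butyldimethylsilyl)oxy]-10-chloro-5,5,9-trimethyl-1-methylidenespiro[5.5]undecan-3-ol
Product: 19 (3R,4S,6S,9R,10S)-4-bromo-10-chloro-5,5,9-trimethyl-1-methylidenespiro[5.5]undecane-3,9-diol
Conditions: HF·pyridine, THF/pyridine, 0 °C to rt
Reagents that add atoms: none
Why: Buffered fluoride cleavage of the tertiary silyl ether; the medium is neither basic enough to disturb the two cis halohydrins nor acidic enough to move the exocyclic alkene.

## Compound list

1 | (R)-linalool | CC(C)=CCC[C@@](C)(O)C=C | starting material
2 | tert-butyl{[(3R)-3,7-dimethylocta-1,6-dien-3-yl]oxy}dimethylsilane | CC(C)=CCC[C@@](C)(O[Si](C)(C)C(C)(C)C)C=C | intermediate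
3 | (4R)-4-[(tert-butyldimethylsilyl)oxy]-4-methylhex-5-enal | O=CCC[C@@](C)(O[Si](C)(C)C(C)(C)C)C=C | intermediate
4 | (4R)-4-[(tert-butyldimethylsilyl)oxy]-4-methylhex-5-enoic acid | OC(=O)CC[C@@](C)(O[Si](C)(C)C(C)(C)C)C=C | intermediate
5 | Barton ester of 4 (2-thioxopyridin-1(2H)-yl ester), not isolated | S=C1C=CC=CN1OC(=O)CC[C@@](C)(O[Si](C)(C)C(C)(C)C)C=C | intermediate
6 | tert-butyl{[(3R)-5-iodo-3-methylpent-1-en-3-yl]oxy}dimethylsilane | ICC[C@@](C)(O[Si](C)(C)C(C)(C)C)C=C | intermediate
7 | 2,6,6-trimethylcyclohex-2-en-1-one | CC1=CCCC(C)(C)C1=O | starting material
8 | {(3R)-3-[(tert-butyldimethylsilyl)oxy]-3-methylpent-4-en-1-yl}lithium, not isolated | [Li]CC[C@@](C)(O[Si](C)(C)C(C)(C)C)C=C | intermediate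
9 | 1-{(3R)-3-[(tert-butyldimethylsilyl)oxy]-3-methylpent-4-en-1-yl}-2,6,6-trimethylcyclohex-2-en-1-ol (both carbinol epimers) | CC1=CCCC(C)(C)C1(O)CC[C@@](C)(O[Si](C)(C)C(C)(C)C)C=C | intermediate
10 | tert-butyl{[(6R,9R,10S)-10-chloro-1,5,5,9-tetramethylspiro[5.5]undec-1-en-9-yl]oxy}dimethylsilane | CC1=CCCC(C)(C)[C@]12CC[C@@](C)(O[Si](C)(C)C(C)(C)C)[C@@H](Cl)C2 | intermediate
11 | (6R,9R,10S)-9-[(tert-butyldimethylsilyl)oxy]-10-chloro-1,5,5,9-tetramethylspiro[5.5]undec-1-en-3-one | CC1=CC(=O)CC(C)(C)[C@]12CC[C@@](C)(O[Si](C)(C)C(C)(C)C)[C@@H](Cl)C2 | intermediate
12 | cross-conjugated trimethylsilyl dienol ether of 11 (3-trimethylsilyloxy-1,3-diene), not isolated | CC1=CC(O[Si](C)(C)C)=CC(C)(C)[C@]12CC[C@@](C)(O[Si](C)(C)C(C)(C)C)[C@@H](Cl)C2 | intermediate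
13 | (4S,6S,9R,10S)-4-bromo-9-[(tert-butyldimethylsilyl)oxy]-10-chloro-1,5,5,9-tetramethylspiro[5.5]undec-1-en-3-one | CC1=CC(=O)[C@@H](Br)C(C)(C)[C@]12CC[C@@](C)(O[Si](C)(C)C(C)(C)C)[C@@H](Cl)C2 | intermediate
14 | (3R,4S,6S,9R,10S)-4-bromo-9-[(tert-butyldimethylsilyl)oxy]-10-chloro-1,5,5,9-tetramethylspiro[5.5]undec-1-en-3-ol | CC1=C[C@@H](O)[C@@H](Br)C(C)(C)[C@]12CC[C@@](C)(O[Si](C)(C)C(C)(C)C)[C@@H](Cl)C2 | intermediate
15 | (3R,4S,6S,9R,10S)-4-bromo-9-[(tert-butyldimethylsilyl)oxy]-10-chloro-1-(hydroxymethyl)-5,5,9-trimethylspiro[5.5]undec-1-en-3-ol | OCC1=C[C@@H](O)[C@@H](Br)C(C)(C)[C@]12CC[C@@](C)(O[Si](C)(C)C(C)(C)C)[C@@H](Cl)C2 | intermediate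
16 | N-allylic N-(2-nitrobenzenesulfonyl)hydrazine from 15, not isolated | NN(CC1=C[C@@H](O)[C@@H](Br)C(C)(C)[C@]12CC[C@@](C)(O[Si](C)(C)C(C)(C)C)[C@@H](Cl)C2)S(=O)(=O)c3ccccc3[N+](=O)[O-] | intermediate
17 | allylic monoalkyl diazene from 16, not isolated | N=NCC1=C[C@@H](O)[C@@H](Br)C(C)(C)[C@]12CC[C@@](C)(O[Si](C)(C)C(C)(C)C)[C@@H](Cl)C2 | intermediate
18 | (3R,4S,6S,9R,10S)-4-bromo-9-[(tert-butyldimethylsilyl)oxy]-10-chloro-5,5,9-trimethyl-1-methylidenespiro[5.5]undecan-3-ol | C=C1C[C@@H](O)[C@@H](Br)C(C)(C)[C@]12CC[C@@](C)(O[Si](C)(C)C(C)(C)C)[C@@H](Cl)C2 | intermediate
19 | (3R,4S,6S,9R,10S)-4-bromo-10-chloro-5,5,9-trimethyl-1-methylidenespiro[5.5]undecane-3,9-diol | C=C1C[C@@H](O)[C@@H](Br)C(C)(C)[C@]12CC[C@@](C)(O)[C@@H](Cl)C2 | target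

## Step count and least certain steps

Total step count: 12. Longest linear sequence: 12 steps (1 to 19); 7 enters at step 5.

Step 6 (key step, proposed new method).
- What may go wrong: after C6–C11 bonding, the C8–C9 bond, aligned with the empty orbital at C10 and pushed by the silyloxy oxygen, may migrate before chloride arrives, which would contract ring B and end in a ketone. The C9 ether oxygen may capture C6 and close an oxaspiro ether. The weakly nucleophilic vinyl group may fail to engage, so that the cation is lost by elimination. The chair preference that sets C6 against C9 may also be small.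
- Fallback with known chemistry, from 9 back to 10: Tsuji–Wacker oxidation of the vinyl group of 9 (PdCl2 cat., Cu(OAc)2 cat., O2, N,N-dimethylacetamide/H2O) should give the methyl ketone F1. Double silylation (LiN(i-Pr)2, Me3SiCl) gives the bis(trimethylsilyl) enol ether F2, in which the C6 oxygen is a silyl ether and the only enolisable side of the ketone is an enol silane. A Lewis acid (TiCl4, CH2Cl2, −78 °C) ionises the allylic silyl ether, and the enol silane carbon C11, a far better nucleophile than a vinyl group, alkylates C6 in an intramolecular SN1 alkylation of the Mukaiyama type to give the spiro ketone F3, with the same chair preference for an equatorial C5. Li(s-Bu)3BH, attacking from the equatorial side, gives the axial C10 alcohol F4, trans to the silyloxy group. An Appel reaction (PPh3, CCl4) replaces the hydroxyl by chlorine with inversion and returns to 10. The displacement at C10 next to the quaternary C9 is the weak point of this detour.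

Step 8.
- What may go wrong: poor facial selectivity in the bromination, because C7 and C11 differ only at the distant C10; and loss of material in repeated separation and re-equilibration.
- Fallback, from 13 (obtained as a mixture with its C4 epimer, the 4R bromo enone F5) to 14: the mixture is not separated. It is reduced with a Corey–Bakshi–Shibata oxazaborolidine and catecholborane instead of i-Bu2AlH, using the catalyst enantiomer that delivers hydride to the C3 face opposite the axial C5 methyl of 13. Catalyst and substrate preferences then coincide for 13 and oppose each other for F5, so 14 should form while F5 stays behind as the ketone, to be re-equilibrated at C4 with a catalytic amine base and returned.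

Step 10.
- What may go wrong: a sluggish ene reaction at an alkene deactivated by the neighbouring carbinol, oxidation of the C3 hydroxyl back to the enone, and over-oxidation of the new alcohol to the enal.
- Fallback, from 13 to 18 without selenium and without transposition: soft enolisation of 13 (Me3SiOTf, Et3N, CH2Cl2, 0 °C) toward the methyl group should give the linear silyl dienol ether F6. Mild buffered hydrolysis (aqueous citric acid, THF, 0 °C) protonates C2 kinetically and gives the β,γ-unsaturated bromo ketone F7. This is reduced at once with i-Bu2AlH at −78 °C, from the face opposite the axial C5 methyl, to give 18. The risk of this detour is enolisation toward C4 instead of the methyl group, and the lability of F7 toward reconjugation.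

Step 5.
- What may go wrong: migration of the silyl group from oxygen to carbon in 8 (retro-Brook shift) before addition, or proton abstraction from the hindered enone instead of addition.
- Fallback, from 6 to 9: the silyl group is removed from 6 (HF·pyridine) to give the iodo alcohol F8. Three equivalents of t-BuLi convert it into an alkoxide-bearing alkyllithium, which has no silyl group to migrate. Addition to 7 gives the diol F9, and TBSOTf/2,6-lutidine silylates the less hindered C9 hydroxyl (the C6 hydroxyl lies between a quaternary and a fully substituted sp2 carbon) to return to 9.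

## Further compounds

F1 | step 6 | (3R)-3-[(tert-butyldimethylsilyl)oxy]-5-(1-hydroxy-2,6,6-trimethylcyclohex-2-en-1-yl)-3-methylpentan-2-one | CC1=CCCC(C)(C)C1(O)CC[C@@](C)(O[Si](C)(C)C(C)(C)C)C(C)=O
F2 | step 6 | bis(trimethylsilyl) enol ether of F1 (C6 trimethylsilyl ether and 2-trimethylsilyloxy-1-ene) | CC1=CCCC(C)(C)C1(O[Si](C)(C)C)CC[C@@](C)(O[Si](C)(C)C(C)(C)C)C(=C)O[Si](C)(C)C
F3 | step 6 | (6R,9R)-9-[(tert-butyldimethylsilyl)oxy]-1,5,5,9-tetramethylspiro[5.5]undec-1-en-10-one | CC1=CCCC(C)(C)[C@]12CC[C@@](C)(O[Si](C)(C)C(C)(C)C)C(=O)C2
F4 | step 6 | (6R,9R,10R)-9-[(tert-butyldimethylsilyl)oxy]-1,5,5,9-tetramethylspiro[5.5]undec-1-en-10-ol | CC1=CCCC(C)(C)[C@]12CC[C@@](C)(O[Si](C)(C)C(C)(C)C)[C@H](O)C2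
F5 | step 8 | (4R,6S,9R,10S)-4-bromo-9-[(tert-butyldimethylsilyl)oxy]-10-chloro-1,5,5,9-tetramethylspiro[5.5]undec-1-en-3-one | CC1=CC(=O)[C@H](Br)C(C)(C)[C@]12CC[C@@](C)(O[Si](C)(C)C(C)(C)C)[C@@H](Cl)C2
F6 | step 10 | {[(4S,6S,9R,10S)-4-bromo-9-[(tert-butyldimethylsilyl)oxy]-10-chloro-5,5,9-trimethyl-1-methylidenespiro[5.5]undec-2-en-3-yl]oxy}trimethylsilane | C=C1C=C(O[Si](C)(C)C)[C@@H](Br)C(C)(C)[C@]12CC[C@@](C)(O[Si](C)(C)C(C)(C)C)[C@@H](Cl)C2
F7 | step 10 | (4S,6S,9R,10S)-4-bromo-9-[(tert-butyldimethylsilyl)oxy]-10-chloro-5,5,9-trimethyl-1-methylidenespiro[5.5]undecan-3-one | C=C1CC(=O)[C@@H](Br)C(C)(C)[C@]12CC[C@@](C)(O[Si](C)(C)C(C)(C)C)[C@@H](Cl)C2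
F8 | step 5 | (3R)-5-iodo-3-methylpent-1-en-3-ol | ICC[C@@](C)(O)C=C
F9 | step 5 | 1-[(3R)-3-hydroxy-3-methylpent-4-en-1-yl]-2,6,6-trimethylcyclohex-2-en-1-ol | CC1=CCCC(C)(C)C1(O)CC[C@@](C)(O)C=C
A1 | alternative 1 | ring A α-bromo ketone with exocyclic methylene and ring B enone ketal (product of the carbenoid ring expansion) | C=C1CC(=O)[C@@H](Br)C(C)(C)[C@]12C=CC3(OCCO3)CC2
A2 | alternative 1 | spiro cyclopentanone precursor of the ring expansion | C=C1CC(=O)C(C)(C)[C@]12C=CC3(OCCO3)CC2
A3 | alternative 2 | ring A cis-bromohydrin spiro ketal (product of the carbonyl-ene closure) | C=C1C[C@@H](O)[C@@H](Br)C(C)(C)C12CCC3(CC2)OCCO3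
A4 | alternative 2 | α-bromo aldehyde with isopropenyl group on C6 (ene precursor) | C=C(C)C1(CCC2(CC1)OCCO2)C(C)(C)[C@H](Br)C=O
A5 | alternative 3 | spiro diene silyl ether (product of the Heck spirocyclisation) | C=C1C[C@@H](O[Si](C)(C)C(C)(C)C)CC(C)(C)[C@]12C=CC3(OCCO3)CC2
A6 | alternative 3 | vinyl bromide precursor of the Heck spirocyclisation | C=C(Br)C[C@@H](O[Si](C)(C)C(C)(C)C)CC(C)(C)C1=CCC2(CC1)OCCO2
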